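You have to choose between ochre and red for the longer chains, and the runs so far do not show how many chains there are, so begin with what can be said without that count.

| flask | G | J | remark | time |
|---|---|---|---|---|
| dusk | 0.14 M | 25 mM | run made earlier |  |
| spring | 0.30 M | 25 mM | run made earlier |  |
| summer | 0.45 M | 25 mM | run made earlier |  |
| ochre | 0.50 M | 25 mM |  | 4.0 h |
| red | 0.15 M | 25 mM |  | 4.0 h |

- dusk (time / min: Z / %, G / %): 25.0: 0, 99.0; 50.0: 2.1, 97.9; 80.0: 2.5, 97.2; 90.0: 3.9, 96.7; 120: 4.3, 95.1
- spring (time / min: Z / %, G / %): 10.0: 2.6, 99.4; 30.0: 1.7, 97.8; 60.0: 4.4, 96.4; 80.0: 6.7, 92.5; 120: 11.0, 87.8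
- summer (time / min: Z / %, G / %): 10.0: 2.2, 98.1; 20.0: 1.0, 98.8; 30.0: 2.0, 97.7; 60.0: 4.4, 96.6; 120: 17.3, 84.0

(scatter of a reading: 1 percentage point)

- the average divides the monomer in chains by the number of chains begun, living and dead together
- reactions considered so far: 2 J -> L; Z + X -> G + X; G + J -> X + Z; G + X -> Z + X
- the earlier runs do not show the number of chains; that part of a forecast is a guess

- which of the two ends with the longer chains by the average number of monomer units in a chain (chains begun, living or dead) ("neither" if they lie within 10%) (ochre / red / neither)
- average number of monomer units in a chain (chains begun, living or dead) at the end, ochre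
- average number of monomer units in a chain (chains begun, living or dead) at the end, red

The summer run looks odd. Its readings show 3.40% of its G lost by 60.0 min and 16.0% by 120 min, so twice the time reads as 4.71 times the loss, more than the time grew, although G is falling. This clears up if X, which turns G into Z, builds up steadily from J: with J held near its charge and the back step from Z to G left out, the logarithm of G then falls with the G charge and the square of time.

Carrying the summer reading forward that way, I reckon that ochre has 53.9% of its G reacted at the end. Each chain begun takes one J, and J is 5.00% of the G charge, so my estimate for ochre is 10.8 units per J charged: reacted G over charged J. Worked from the G actually reacted, this ratio is a floor on the average length, since chains begun are at most the J charged; mine rests on an estimate of that G. I expect ochre to be longer, but this estimate does not prove it.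

The forecast says ochre, with 65 for ochre and 22 for red, and adds: “The ratio of about 3 is robust, but the absolute values are not”. On my reacted G, its ochre value asks 16.6% of the J to begin chains.

    2 J → L (k = 0.210 L mol⁻¹ min⁻¹)
    Z + X → G + X, rate k2*[X] as long as [Z] is above zero (k = 0.0240 min⁻¹)
    G + J → X + Z (k = 0.0150 L mol⁻¹ min⁻¹)
    G + X → Z + X, rate k4*[X]*[G] (k = 0.270 L mol⁻¹ min⁻¹)

Ochre is longer, 14.9 against 3.12 in red. With 38.5% of its G reacted, ochre has 7.71 units per J charged, so 51.6% of its J began chains; left until 10 h, it has 14.2 against an average of 24.6, a share of 57.9%. In ochre at 2.29 h, J goes 2.8 times faster into chains than into L, and at 4.00 h, with 10% of its charge left, 4.3 times faster.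

Readings and results come from a simulation with constants of no real substance; the scatter is artificial.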